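**Plan**
Atom labels: ring oxygen O1, lactone carbonyl C2, C3, enol carbon C4, stereocentre C5 with its CH2OH group; C1' is the side-chain ketone.
Cuts, in retrosynthetic order: the benzyl group on the C5 CH2OH oxygen, the ring bond C2–C3, O1–C2, C3–C4, C1'–C3.
Enabling feature: C2 is bonded only to O1, its own carbonyl oxygen and C3, so it is a carbonic acid carbon. C3 lies between the ketone-level carbons C1' and C4, so a single carbonyl unit can be hung on O1 and closed onto the soft central carbon of a 1,3-diketone.
Forward: O-benzyl-L-serine 1 becomes the O-silylated glycerate ester 4, and 13-methyltetradecanoic acid 5 with MeLi 6 gives methyl ketone 8. A crossed Claisen condensation joins them at C3–C4 to give diketone 11. After desilylation, CDI 13 is placed on O1 (14), the only ring, the furan-2(5H)-one, closes at C2–C3 (16), and hydrogenolysis gives 17.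
Stereochemistry: C5 (S) is the alpha-carbon of 1. It is carried over with retention in the diazotisation and is never deprotonated afterwards. There is no other stereocentre.

Key step: step 8

Assumption: 1, 5, 6 and 13 are catalogue chemicals; the 1,3-diketones are written in the diketo form and the 3-acyltetronic acids as the 4-hydroxy tautomer of the target SMILES, although all are rapidly equilibrating enol mixtures.

Step 1
Reactants: 1 O-benzyl-L-serine
Product: 2 (S)-3-(benzyloxy)-2-hydroxypropanoic acid
Conditions: NaNO2 (1.5 equiv), 1 M aq H2SO4, 0 °C to rt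
Reagents that add atoms: water, O
Why: Diazotisation of an alpha-amino acid runs through carboxylate participation (alpha-lactone) and opening by water, a double inversion, so the S configuration that becomes C5 should be retained, and the benzyl ether is inert to cold dilute acid.

Step 2
Reactants: 2 (S)-3-(benzyloxy)-2-hydroxypropanoic acid
Product: 3 methyl (S)-3-(benzyloxy)-2-hydroxypropanoate
Conditions: MeOH, cat. H2SO4, reflux
Reagents that add atoms: methanol, CO
Why: Fischer esterification in a large excess of methanol outruns self-esterification of the hydroxy acid and does not touch the stereocentre or the benzyl ether.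

Step 3
Reactants: 3 methyl (S)-3-(benzyloxy)-2-hydroxypropanoate
Product: 4 methyl (S)-3-(benzyloxy)-2-[(triethylsilyl)oxy]propanoate
Conditions: Et3SiCl, imidazole, CH2Cl2, 0 °C to rt
Reagents that add atoms: chlorotriethylsilane, CC[Si](Cl)(CC)CC
Why: Imidazole-promoted silylation of a secondary alcohol is routine, and the triethylsilyl ether tolerates lithium enolates at low temperature yet leaves under nearly neutral fluoride conditions, which the later hydroxy diketone demands.

Step 4
Reactants: 5 13-methyltetradecanoic acid; 6 methyllithium
Product: 8 14-methylpentadecan-2-one, via dilithium gem-diolate 7 (not isolated)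
Conditions: MeLi (2.1 equiv), THF, 0 °C; poured into ice-cold 1 M HCl
Reagents that add atoms: methyllithium 6, [Li]C
Why: Addition of an organolithium to a lithium carboxylate stops at gem-diolate 7, which cannot collapse until the inverse acid quench has destroyed residual MeLi, so the methyl ketone rather than the tertiary alcohol should result.

Step 5
Reactants: 8 14-methylpentadecan-2-one; 4 methyl (S)-3-(benzyloxy)-2-[(triethylsilyl)oxy]propanoate
Product: 11 (S)-1-(benzyloxy)-17-methyl-2-[(triethylsilyl)oxy]octadecane-3,5-dione, via lithium enolate 9 (not isolated), via lithium diketonate 10 (not isolated)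
Conditions: LiN(iPr)2 (LDA, 2.1 equiv), 8 (2.0 equiv), THF, −78 °C; then 4 (1.0 equiv), −78 to −30 °C; AcOH in THF, pH 7 buffer
Reagents that add atoms: none
Why: In this crossed Claisen condensation LDA deprotonates the methyl side of 8 under kinetic control, enolate 9 adds to the ester carbonyl activated by its alpha-oxygen, and the second equivalent of 9 converts the product into diketonate 10, whose charge stops further attack and shields the neighbouring stereocentre, while regenerated 8 is recovered.

Step 6
Reactants: 11 (S)-1-(benzyloxy)-17-methyl-2-[(triethylsilyl)oxy]octadecane-3,5-dione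
Product: 12 (S)-1-(benzyloxy)-2-hydroxy-17-methyloctadecane-3,5-dione
Conditions: Bu4NF/AcOH (1:1, 1.5 equiv), THF, 0 °C; cold pH 7 phosphate work-up, toluene azeotrope, crude product used at once
Reagents that add atoms: none
Why: Acetic acid-buffered fluoride cleavage of a triethylsilyl ether is a standard method for acid- and base-sensitive carbonyl compounds, and the near-neutral medium, low temperature and omission of chromatography are meant to hold back acid-catalysed cyclodehydration and enediol epimerisation.

Step 7
Reactants: 12 (S)-1-(benzyloxy)-2-hydroxy-17-methyloctadecane-3,5-dione; 13 1,1'-carbonyldiimidazole (CDI)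
Product: 14 (S)-1-(benzyloxy)-17-methyl-3,5-dioxooctadecan-2-yl 1H-imidazole-1-carboxylate
Conditions: CDI (1.1 equiv), CH2Cl2, 0 °C to rt; cold water wash, crude product carried on
Reagents that add atoms: 1,1'-carbonyldiimidazole 13, O=C(n1ccnc1)n1ccnc1
Why: Alcoholysis of CDI is the standard route to alkyl imidazole-1-carboxylates, O1 is the only site acylated irreversibly because an enol carbamate is returned by the liberated imidazole, and capping O1 removes the nucleophile of the furanone-forming side path.

Step 8
Reactants: 14 (S)-1-(benzyloxy)-17-methyl-3,5-dioxooctadecan-2-yl 1H-imidazole-1-carboxylate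
Product: 16 (S)-5-[(benzyloxy)methyl]-4-hydroxy-3-(13-methyltetradecanoyl)furan-2(5H)-one, via DBU-H tetronate salt 15 (not isolated)
Conditions: DBU (2.0 equiv), DMAP (0.1 equiv), MeCN (0.03 M), 0 °C to rt; then cold 1 M HCl
Reagents that add atoms: none
Why: Proposed new method: DBU removes a C3 proton of the 1,3-diketone, the diketonate carbon adds to the carbamate carbonyl C2 held on O1, and the tetrahedral intermediate releases imidazolide, so the C2–C3 bond and the lactone ring arise in one event. The closest known reaction types are the base-mediated closure of O-alkoxycarbonyl alpha-hydroxy ketones to tetronic acids and the C-acylation of 1,3-dicarbonyl anions by acyl imidazoles, and the new element is their union on an acyclic alpha'-oxygenated 1,3-diketone. The single ring closes in the 5-exo-trig mode at C2 and counts as enolexo, because the charge can rest on the C1' oxygen while the C3–C4 bond twists to bring C3 over C2. No stereocentre is created, and C5 should stay S because the negative charge already spread over C4 puts a second deprotonation at C5, and with it loss of benzyl oxide, beyond the reach of DBU. The step needs carbon rather than oxygen acylation: attack through the C4 oxygen gives a five-membered enol carbonate that is still an acyl donor and is reopened by imidazole or DMAP, whereas attack through C3 ends in salt 15 of a strongly acidic tricarbonyl compound, so the equilibria should drain towards 15. Cold dilute HCl then liberates 16.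

Step 9
Reactants: 16 (S)-5-[(benzyloxy)methyl]-4-hydroxy-3-(13-methyltetradecanoyl)furan-2(5H)-one
Product: 17 (S)-4-hydroxy-5-(hydroxymethyl)-3-(13-methyltetradecanoyl)furan-2(5H)-one
Conditions: H2 (1 atm), 10% Pd/C, EtOAc, rt; filtration, dilute HCl wash, crystallisation (no silica gel, which hands metal ions to the chelating product)
Reagents that add atoms: none
Why: Catalytic hydrogenolysis of a primary benzyl ether is routine, the enolised tricarbonyl unit behaves as a vinylogous acid that should resist hydrogenation at one atmosphere, and C5 is not involved.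

**Compound list**
1 | O-benzyl-L-serine | N[C@@H](COCc1ccccc1)C(=O)O | starting material
2 | (S)-3-(benzyloxy)-2-hydroxypropanoic acid | O[C@@H](COCc1ccccc1)C(=O)O | intermediate
3 | methyl (S)-3-(benzyloxy)-2-hydroxypropanoate | O[C@@H](COCc1ccccc1)C(=O)OC | intermediate
4 | methyl (S)-3-(benzyloxy)-2-[(triethylsilyl)oxy]propanoate | CC[Si](CC)(CC)O[C@@H](COCc1ccccc1)C(=O)OC | intermediate
5 | 13-methyltetradecanoic acid | CC(C)CCCCCCCCCCCC(=O)O | starting material
6 | methyllithium | [Li]C | starting material
7 | dilithium 14-methylpentadecane-2,2-diolate (gem-diolate, not isolated) | CC(C)CCCCCCCCCCCC(C)([O-])[O-].[Li+].[Li+] | intermediate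
8 | 14-methylpentadecan-2-one | CC(C)CCCCCCCCCCCC(C)=O | intermediate
9 | lithium 14-methylpentadec-1-en-2-olate (kinetic enolate, not isolated) | CC(C)CCCCCCCCCCCC(=C)[O-].[Li+] | intermediate
10 | lithium (S)-1-(benzyloxy)-17-methyl-3,5-dioxo-2-[(triethylsilyl)oxy]octadecan-4-ide (diketonate, not isolated) | CC(C)CCCCCCCCCCCC(=O)[CH-]C(=O)[C@H](COCc1ccccc1)O[Si](CC)(CC)CC.[Li+] | intermediate
11 | (S)-1-(benzyloxy)-17-methyl-2-[(triethylsilyl)oxy]octadecane-3,5-dione | CC(C)CCCCCCCCCCCC(=O)CC(=O)[C@H](COCc1ccccc1)O[Si](CC)(CC)CC | intermediate
12 | (S)-1-(benzyloxy)-2-hydroxy-17-methyloctadecane-3,5-dione | CC(C)CCCCCCCCCCCC(=O)CC(=O)[C@H](COCc1ccccc1)O | intermediate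
13 | 1,1'-carbonyldiimidazole (CDI) | O=C(n1ccnc1)n1ccnc1 | starting material
14 | (S)-1-(benzyloxy)-17-methyl-3,5-dioxooctadecan-2-yl 1H-imidazole-1-carboxylate | CC(C)CCCCCCCCCCCC(=O)CC(=O)[C@H](COCc1ccccc1)OC(=O)n1ccnc1 | intermediate
15 | 1,8-diazabicyclo[5.4.0]undec-7-enium (S)-5-[(benzyloxy)methyl]-3-(13-methyltetradecanoyl)-2-oxo-2,5-dihydrofuran-4-olate (not isolated) | CC(C)CCCCCCCCCCCC(=O)C1=C([O-])[C@H](COCc2ccccc2)OC1=O.C1CCC2=[NH+]CCCN2CC1 | intermediate
16 | (S)-5-[(benzyloxy)methyl]-4-hydroxy-3-(13-methyltetradecanoyl)furan-2(5H)-one | CC(C)CCCCCCCCCCCC(=O)C1=C(O)[C@H](COCc2ccccc2)OC1=O | intermediate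
17 | (S)-4-hydroxy-5-(hydroxymethyl)-3-(13-methyltetradecanoyl)furan-2(5H)-one | CC(C)CCCCCCCCCCCC(=O)C1=C(O)[C@H](CO)OC1=O | target

Total step count: 9.
Longest linear sequence: 8 steps from 1 (steps 1, 2, 3, 5, 6, 7, 8, 9). Step 4 is a one-step side branch.

**Steps most likely to fail**

Step 8. Oxygen acylation may fail to revert. Acyl transfer between molecules may compete. The closure may also be slow, because the diketonate has to twist out of conjugation before C3 can reach C2. The fallback uses the known Lacey–Dieckmann approach, which closes the ring at C3–C4 instead. It sets out from 5 and 3 and comes back at 16. Acid 5 is condensed with Meldrum's acid (DCC, DMAP, CH2Cl2) to 5-(1-hydroxy-13-methyltetradecylidene)-2,2-dimethyl-1,3-dioxane-4,6-dione F1. Heating F1 with hydroxy ester 3 in toluene gives methyl (S)-3-(benzyloxy)-2-[(15-methyl-3-oxohexadecanoyl)oxy]propanoate F2. Bu4NF in THF at rt then brings about the Dieckmann condensation of the active methylene onto the methyl ester to give 16.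

Step 6. While the alcohol is uncapped, the freed hydroxyl may add to C1' and lose water (cyclodehydration). C5 may also epimerise through the enediol during the time that fluoride and acetic acid need to act. The fallback has no silyl group and no deprotection step. It sets out from 2, uses enolate 9, and comes back at 12. Acid 2 is converted with 2,2-dimethoxypropane and cat. TsOH in CH2Cl2 into (S)-5-[(benzyloxy)methyl]-2,2-dimethyl-1,3-dioxolan-4-one F3, which is protecting group and activated acyl donor in one. Acylation of lithium enolates by such dioxolanones is known. Enolate 9 opens F3 in THF at −78 °C, and a cold pH 7 quench sheds the acetonide carbon and releases 12 only minutes before CDI is added.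

Step 5. Proton transfer may win over addition. Enolisation of ester 4 would erode the configuration and trigger beta-elimination of benzyl oxide. The regenerated ketone may scramble the kinetic enolate, and the product consumes a second equivalent of the valuable ketone. The fallback replaces the acylation by an aldol addition and an oxidation. It sets out from 4 and comes back at 11. iBu2AlH in toluene at −78 °C reduces 4 to (S)-3-(benzyloxy)-2-[(triethylsilyl)oxy]propanal F4. Enolate 9 (1.1 equiv, THF, −78 °C) adds to give (2S)-1-(benzyloxy)-3-hydroxy-17-methyl-2-[(triethylsilyl)oxy]octadecan-5-one F5 as both C3 epimers, a mixture that does not matter. Dess–Martin periodinane (CH2Cl2, NaHCO3) then oxidises the carbinol to diketone 11.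

**Further compounds**
F1 | step 8 | 5-(1-hydroxy-13-methyltetradecylidene)-2,2-dimethyl-1,3-dioxane-4,6-dione | CC(C)CCCCCCCCCCCC(O)=C1C(=O)OC(C)(C)OC1=O
F2 | step 8 | methyl (S)-3-(benzyloxy)-2-[(15-methyl-3-oxohexadecanoyl)oxy]propanoate | CC(C)CCCCCCCCCCCC(=O)CC(=O)O[C@@H](COCc1ccccc1)C(=O)OC
F3 | step 6 | (S)-5-[(benzyloxy)methyl]-2,2-dimethyl-1,3-dioxolan-4-one | CC1(C)OC(=O)[C@H](COCc2ccccc2)O1
F4 | step 5 | (S)-3-(benzyloxy)-2-[(triethylsilyl)oxy]propanal | O=C[C@H](COCc1ccccc1)O[Si](CC)(CC)CC
F5 | step 5 | (2S)-1-(benzyloxy)-3-hydroxy-17-methyl-2-[(triethylsilyl)oxy]octadecan-5-one (both C3 epimers) | CC(C)CCCCCCCCCCCC(=O)CC(O)[C@H](COCc1ccccc1)O[Si](CC)(CC)CC
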